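## Plan

Numbering used: 1,2-dioxane O1–O2–C3(CH2CO2Me)–C4(Et)–C5–C6(Et); side chain C7H2–C8(Me)=C9H–C10H(Et)–C11H=C12H–C13–C14.

- **Enabling feature:** O1–C6–C7H2–C8(Me)=C9 is a homoallylic tertiary peroxide, the product pattern of a cyclopropylcarbinyl-to-homoallyl opening. C6–C7–C8 is therefore folded back into a cyclopropane carrying a carbinol at C9, and the first cut is O1–C6, with the C3 hydroperoxide as internal nucleophile.
- **Further cuts, in order:** C3–O2 (peroxide 1,4-addition to a C1–C3 enal), C2=C3 (Wittig), C4–ethyl and C3–O (carboalumination/oxidation of an allyl group), C9–C10 (allylboration), C7 (CH2 transfer to a C6=C8 alkene), C8–CH3 and C6–C5 (carbomagnesiation/allylation of pent-2-yn-1-ol).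
- **Forward order:** alkyne → tetrasubstituted allylic alcohol → cyclopropane (a temporary ring) → C10–C14 arm → C4 → C1–C3 with the peroxide → strain-release closure of the 1,2-dioxane, the only ring of the target, in the last step.
- **Stereochemistry:** C10 and 11E come from an α-chiral allylboronate; C6 from ligand-controlled cyclopropanation, then inversion in the last step; C4 from the zirconocene catalyst; C3 from the aminocatalyst; 8E from the geometry of the ring opening. The cyclopropane carbon C8 and the C9 carbinol are sacrificial stereocentres.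

Key step: step 14

Remark: the sense of induction written for the chiral reagents of steps 3, 5, 8 and 11 follows the accepted transition-state models for the parent substrate classes; if one of them ran with the opposite sense on these substrates, its enantiomer would be used.

## Route

Step 1
Reactants: 1 but-1-yne
Product: 2 2-[(1E)-but-1-en-1-yl]-4,4,5,5-tetramethyl-1,3,2-dioxaborolane
Conditions: HBpin, Cp2ZrHCl (5 mol %), CH2Cl2, sealed vessel, 25 °C
Reagents that add atoms: pinacolborane, [H]B1OC(C)(C)C(C)(C)O1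
Why: Cp2ZrHCl-catalysed syn hydroboration of the terminal alkyne places boron at the terminus and should give only the E-alkenylboronate.

Step 2
Reactants: 3 propan-1-ol; 4 N,N-diisopropylcarbamoyl chloride
Product: 5 propyl N,N-diisopropylcarbamate
Conditions: NaH, THF, 0 °C to reflux
Reagents that add atoms: none
Why: O-acylation of the sodium alkoxide by the carbamoyl chloride gives the carbamate that directs the α-lithiation of step 3.

Step 3
Reactants: 5 propyl N,N-diisopropylcarbamate; 2 2-[(1E)-but-1-en-1-yl]-4,4,5,5-tetramethyl-1,3,2-dioxaborolane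
Product: 8 2-[(3S,4E)-hept-4-en-3-yl]-4,4,5,5-tetramethyl-1,3,2-dioxaborolane, via lithiated carbamate 6 (not isolated), via boronate complex 7 (not isolated)
Conditions: sBuLi, (+)-sparteine, Et2O, −78 °C; then 2, −78 °C; then warm to 35 °C
Reagents that add atoms: none
Why: sparteine-mediated enantioselective α-lithiation of the carbamate, borylation with retention and 1,2-metallate shift of the alkenyl group with inversion (lithiation–borylation) should give the α-chiral allylic boronate of S configuration with the E alkene unchanged.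

Step 4
Reactants: 9 pent-2-yn-1-ol; 10 allyl bromide
Product: 12 (2Z)-3-ethyl-2-methylhexa-2,5-dien-1-ol, via magnesium chelate 11 (not isolated)
Conditions: MeMgBr (2.5 equiv), CuI (10 mol %), THF, −10 °C to reflux; then 10, 0 °C to rt; aq. NH4Cl
Reagents that add atoms: methylmagnesium bromide, C[Mg]Br
Why: CuI-catalysed anti-carbomagnesiation of the propargylic alkoxide puts methyl on C2 and magnesium on C3 inside a five-membered chelate, and allylation of this alkenylmagnesium with retention fixes the tetrasubstituted alkene with CH2OH and allyl cis.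

Step 5
Reactants: 12 (2Z)-3-ethyl-2-methylhexa-2,5-dien-1-ol
Product: 13 [(1R,2S)-2-ethyl-1-methyl-2-(prop-2-en-1-yl)cyclopropyl]methanol
Conditions: Zn(CH2I)2·DME (from Et2Zn, CH2I2, DME), (4S,5S)-2-butyl-N,N,N',N'-tetramethyl-1,3,2-dioxaborolane-4,5-dicarboxamide (1.2 equiv), CH2Cl2, −10 °C to rt
Reagents that add atoms: diiodomethane, ICI
Why: Charette asymmetric Simmons–Smith cyclopropanation, in which the alkoxide bound to the chiral dioxaborolane directs CH2 from Zn(CH2I)2 to one face of the allylic alkene only (the isolated allyl alkene is not directed), the syn addition turning the alkene geometry into the cis relation of CH2OH and allyl and the (S,S) ligand setting both quaternary centres as 1R,2S.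

Step 6
Reactants: 13 [(1R,2S)-2-ethyl-1-methyl-2-(prop-2-en-1-yl)cyclopropyl]methanol
Product: 14 (1R,2S)-2-ethyl-1-methyl-2-(prop-2-en-1-yl)cyclopropane-1-carbaldehyde
Conditions: Dess–Martin periodinane, NaHCO3, CH2Cl2, 0 °C to rt
Reagents that add atoms: none
Why: Dess–Martin oxidation of the neopentyl-type primary alcohol should give the non-enolisable aldehyde without touching alkene or cyclopropane.

Step 7
Reactants: 14 (1R,2S)-2-ethyl-1-methyl-2-(prop-2-en-1-yl)cyclopropane-1-carbaldehyde; 8 2-[(3S,4E)-hept-4-en-3-yl]-4,4,5,5-tetramethyl-1,3,2-dioxaborolane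
Product: 17 (1R,2R,3E)-2-ethyl-1-[(1R,2S)-2-ethyl-1-methyl-2-(prop-2-en-1-yl)cyclopropyl]hex-3-en-1-ol, via butyl ate complex 15 (not isolated), via borinic ester 16 (not isolated)
Conditions: 8 (1.2 equiv), nBuLi, THF, −78 °C; (CF3CO)2O, −78 °C; then 14, −78 °C to rt; aq. NaOH
Reagents that add atoms: none
Why: conversion of the pinacol boronate into the more reactive borinic ester and allylboration through a chair transition state with the α-ethyl group equatorial should transfer the boronate chirality to C10 (R), give the anti carbinol (R) from the E γ-substituent, and form the new alkene with E geometry.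

Step 8
Reactants: 17 (1R,2R,3E)-2-ethyl-1-[(1R,2S)-2-ethyl-1-methyl-2-(prop-2-en-1-yl)cyclopropyl]hex-3-en-1-ol
Product: 19 (1R,2R,3E)-2-ethyl-1-{(1R,2S)-2-ethyl-2-[(2R)-2-ethyl-3-hydroxypropyl]-1-methylcyclopropyl}hex-3-en-1-ol, via bis(diethylalane) 18 (not isolated)
Conditions: Et3Al (3.5 equiv), (−)-bis(1-neomenthylindenyl)zirconium dichloride (5–8 mol %), CH2Cl2, 0 °C to rt; then O2, 0 °C; aq. NaOH
Reagents that add atoms: triethylaluminium, CC[Al](CC)CC; dioxygen, O=O
Why: the ZACA reaction (asymmetric carboalumination under the chiral zirconocene dichloride) adds ethyl to the internal carbon and aluminium to the terminus of the monosubstituted alkene only, the catalyst controlling the face (4R), and oxidation of the C–Al bond with O2 gives the primary alcohol.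

Step 9
Reactants: 19 (1R,2R,3E)-2-ethyl-1-{(1R,2S)-2-ethyl-2-[(2R)-2-ethyl-3-hydroxypropyl]-1-methylcyclopropyl}hex-3-en-1-ol
Product: 21 (2E,4R)-4-ethyl-5-{(1S,2R)-1-ethyl-2-[(1R,2R,3E)-2-ethyl-1-hydroxyhex-3-en-1-yl]-2-methylcyclopropyl}pent-2-enal, via aldehyde 20 (not isolated)
Conditions: PhI(OAc)2 (1.1 equiv), TEMPO (10 mol %), CH2Cl2, rt; then Ph3P=CHCHO (1.5 equiv), 40 °C
Reagents that add atoms: (triphenylphosphoranylidene)acetaldehyde, O=CC=P(c1ccccc1)(c1ccccc1)c1ccccc1
Why: TEMPO/PhI(OAc)2 oxidises the primary alcohol in preference to the hindered secondary carbinol, and the stabilised ylide converts the α-branched aldehyde in the same flask, before it can epimerise, into the E enal (Wittig reaction).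

Step 10
Reactants: 22 2,3-dimethylbut-2-ene
Product: 23 2-methoxypropan-2-yl hydroperoxide
Conditions: O3, MeOH/CH2Cl2, −78 °C
Reagents that add atoms: ozone, [O-][O+]=O; methanol, CO
Why: ozonolysis of the tetrasubstituted alkene in methanol traps the carbonyl oxide as the α-methoxy hydroperoxide, a hydroperoxide donor whose ketal carbon is later removed with mild acid.

Step 11
Reactants: 21 (2E,4R)-4-ethyl-5-{(1S,2R)-1-ethyl-2-[(1R,2R,3E)-2-ethyl-1-hydroxyhex-3-en-1-yl]-2-methylcyclopropyl}pent-2-enal; 23 2-methoxypropan-2-yl hydroperoxide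
Product: 24 (3R,4R)-4-ethyl-5-{(1S,2R)-1-ethyl-2-[(1R,2R,3E)-2-ethyl-1-hydroxyhex-3-en-1-yl]-2-methylcyclopropyl}-3-[(2-methoxypropan-2-yl)peroxy]pentanal
Conditions: (R)-2-[diphenyl(trimethylsilyloxy)methyl]pyrrolidine (20 mol %), PhCO2H (10 mol %), toluene, 0 °C
Reagents that add atoms: none
Why: iminium-ion organocatalysis, in which the hydroperoxide adds 1,4 to the E iminium ion from the face left open by the diphenyl(silyloxy)methyl group (the R catalyst giving 3R) and protonation of the resulting enamine by the acid co-catalyst outruns closure to the epoxide.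

Step 12
Reactants: 24 (3R,4R)-4-ethyl-5-{(1S,2R)-1-ethyl-2-[(1R,2R,3E)-2-ethyl-1-hydroxyhex-3-en-1-yl]-2-methylcyclopropyl}-3-[(2-methoxypropan-2-yl)peroxy]pentanal
Product: 25 (3R,4R)-4-ethyl-5-{(1S,2R)-1-ethyl-2-[(1R,2R,3E)-2-ethyl-1-hydroxyhex-3-en-1-yl]-2-methylcyclopropyl}-3-[(2-methoxypropan-2-yl)peroxy]pentanoic acid
Conditions: NaClO2, NaH2PO4, 2-methylbut-2-ene, tBuOH/H2O, 0 °C
Reagents that add atoms: sodium chlorite, [Na+].[O-]Cl=O
Why: Pinnick oxidation converts the aldehyde into the acid under buffered conditions that should spare the peroxide, the alkene (HOCl is scavenged) and the ketal.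

Step 13
Reactants: 25 (3R,4R)-4-ethyl-5-{(1S,2R)-1-ethyl-2-[(1R,2R,3E)-2-ethyl-1-hydroxyhex-3-en-1-yl]-2-methylcyclopropyl}-3-[(2-methoxypropan-2-yl)peroxy]pentanoic acid
Product: 27 methyl (3R,4R)-4-ethyl-5-{(1S,2R)-1-ethyl-2-[(1R,2R,3E)-2-ethyl-1-hydroxyhex-3-en-1-yl]-2-methylcyclopropyl}-3-hydroperoxypentanoate, via methyl ester peroxyketal 26 (not isolated)
Conditions: TMSCHN2 (1.1 equiv), PhMe/MeOH, 0 °C; then pyridinium p-toluenesulfonate (10 mol %), MeOH, rt
Reagents that add atoms: trimethylsilyldiazomethane, C[Si](C)(C)C=[N+]=[N-]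
Why: methylation of the acid by diazomethane released from TMSCHN2 and methanol, then acid-catalysed methanolysis of the peroxyketal, frees the hydroperoxide without any base, which would cause Kornblum–DeLaMare or retro-Michael loss of the β-peroxy ester.

Step 14
Reactants: 27 methyl (3R,4R)-4-ethyl-5-{(1S,2R)-1-ethyl-2-[(1R,2R,3E)-2-ethyl-1-hydroxyhex-3-en-1-yl]-2-methylcyclopropyl}-3-hydroperoxypentanoate
Product: 28 methyl 2-[(3R,4R,6R)-4,6-diethyl-6-[(2E,4R,5E)-4-ethyl-2-methylocta-2,5-dien-1-yl]-1,2-dioxan-3-yl]acetate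
Conditions: Bi(OTf)3 (5 mol %), CH2Cl2/(CF3)2CHOH (9:1), 4 Å molecular sieves, −30 °C to 0 °C
Reagents that add atoms: none
Why: Proposed new method: the acid ionises the C9 carbinol, the C6–C8 bond of the cyclopropane participates so that the positive charge is relayed to the fully substituted C6 (cyclopropylcarbinyl/bicyclobutonium ion), and the terminal oxygen of the C3 hydroperoxide attacks C6 from the side opposite the departing C8, which opens the three-membered ring, releases its strain and forms the O1–C6 bond, the C8=C9 alkene and water. The closest known reaction type is the stereoinvertive nucleophilic substitution at a quaternary cyclopropane carbon of cyclopropyl carbinols by halide, azide, water or alcohols (a Julia–Johnson-type homoallylic ring opening), which has not been shown with a hydroperoxide or in an intramolecular, peroxide-ring-forming mode; hydroperoxides are known to capture acid-generated carbocations, and the α-effect makes the OOH terminus the best internal nucleophile. The 1,2-dioxane closes 6-exo-tet, with C6 as ring atom and the breaking C6–C8 bond exocyclic. C6 is the only new stereocentre and is set by inversion of the (S)-configured cyclopropane carbon installed in step 5, so attack anti to C8 gives 6R, while C3, C4 and C10 are not touched. The step needs site selectivity, E geometry and survival of the O–O bond: C6 carries most of the charge and alone leads to a six-membered ring (attack at C9 would need an eight-membered one), the branched C10 substituent lies away from the substituted ring face in the bisected cation and so ends cis to the C8 methyl (8E), and catalytic acid at low temperature in a weakly nucleophilic medium should avoid Hock-type cleavage of the secondary hydroperoxide and re-ionisation of the product.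

## Compound list

1 | but-1-yne | CCC#C | starting material
2 | 2-[(1E)-but-1-en-1-yl]-4,4,5,5-tetramethyl-1,3,2-dioxaborolane | CC/C=C/B1OC(C)(C)C(C)(C)O1 | intermediate
3 | propan-1-ol | CCCO | starting material
4 | N,N-diisopropylcarbamoyl chloride | CC(C)N(C(C)C)C(Cl)=O | starting material
5 | propyl N,N-diisopropylcarbamate | CCCOC(=O)N(C(C)C)C(C)C | intermediate
6 | (1R)-1-lithiopropyl N,N-diisopropylcarbamate (as its sparteine complex) | CC[C@@H]([Li])OC(=O)N(C(C)C)C(C)C | intermediate
7 | lithium [(1E)-but-1-en-1-yl][(1R)-1-(diisopropylcarbamoyloxy)propyl]pinacolatoborate | [Li+].CC[C@H](OC(=O)N(C(C)C)C(C)C)[B-]1(/C=C/CC)OC(C)(C)C(C)(C)O1 | intermediate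
8 | 2-[(3S,4E)-hept-4-en-3-yl]-4,4,5,5-tetramethyl-1,3,2-dioxaborolane | CC[C@H](B1OC(C)(C)C(C)(C)O1)/C=C/CC | intermediate
9 | pent-2-yn-1-ol | CCC#CCO | starting material
10 | allyl bromide (3-bromoprop-1-ene) | C=CCBr | starting material
11 | 3-ethyl-4-methyl-2,5-dihydro-1,2-oxamagnesole (five-membered alkenylmagnesium alkoxide chelate) | CCC1=C(C)CO[Mg]1 | intermediate
12 | (2Z)-3-ethyl-2-methylhexa-2,5-dien-1-ol | OC/C(C)=C(\CC=C)CC | intermediate
13 | [(1R,2S)-2-ethyl-1-methyl-2-(prop-2-en-1-yl)cyclopropyl]methanol | OC[C@]1(C)C[C@]1(CC)CC=C | intermediate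
14 | (1R,2S)-2-ethyl-1-methyl-2-(prop-2-en-1-yl)cyclopropane-1-carbaldehyde | O=C[C@]1(C)C[C@]1(CC)CC=C | intermediate
15 | lithium butyl[(3S,4E)-hept-4-en-3-yl]pinacolatoborate | [Li+].CCCC[B-]1([C@@H](CC)/C=C/CC)OC(C)(C)C(C)(C)O1 | intermediate
16 | 2,3-dimethyl-3-(trifluoroacetoxy)butan-2-yl butyl[(3S,4E)-hept-4-en-3-yl]borinate | CCCCB(OC(C)(C)C(C)(C)OC(=O)C(F)(F)F)[C@@H](CC)/C=C/CC | intermediate
17 | (1R,2R,3E)-2-ethyl-1-[(1R,2S)-2-ethyl-1-methyl-2-(prop-2-en-1-yl)cyclopropyl]hex-3-en-1-ol | CC/C=C/[C@@H](CC)[C@@H](O)[C@]1(C)C[C@]1(CC)CC=C | intermediate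
18 | O,C-bis(diethylaluminium) derivative of 19 (alkoxide OAlEt2 at C9, CH2AlEt2 at C3) | CC/C=C/[C@@H](CC)[C@@H](O[Al](CC)CC)[C@]1(C)C[C@]1(CC)C[C@@H](CC)C[Al](CC)CC | intermediate
19 | (1R,2R,3E)-2-ethyl-1-{(1R,2S)-2-ethyl-2-[(2R)-2-ethyl-3-hydroxypropyl]-1-methylcyclopropyl}hex-3-en-1-ol | CC/C=C/[C@@H](CC)[C@@H](O)[C@]1(C)C[C@]1(CC)C[C@@H](CC)CO | intermediate
20 | (2R)-2-ethyl-3-{(1S,2R)-1-ethyl-2-[(1R,2R,3E)-2-ethyl-1-hydroxyhex-3-en-1-yl]-2-methylcyclopropyl}propanal | CC/C=C/[C@@H](CC)[C@@H](O)[C@]1(C)C[C@]1(CC)C[C@@H](CC)C=O | intermediate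
21 | (2E,4R)-4-ethyl-5-{(1S,2R)-1-ethyl-2-[(1R,2R,3E)-2-ethyl-1-hydroxyhex-3-en-1-yl]-2-methylcyclopropyl}pent-2-enal | CC/C=C/[C@@H](CC)[C@@H](O)[C@]1(C)C[C@]1(CC)C[C@@H](CC)/C=C/C=O | intermediate
22 | 2,3-dimethylbut-2-ene | CC(C)=C(C)C | starting material
23 | 2-methoxypropan-2-yl hydroperoxide | COC(C)(C)OO | intermediate
24 | (3R,4R)-4-ethyl-5-{(1S,2R)-1-ethyl-2-[(1R,2R,3E)-2-ethyl-1-hydroxyhex-3-en-1-yl]-2-methylcyclopropyl}-3-[(2-methoxypropan-2-yl)peroxy]pentanal | CC/C=C/[C@@H](CC)[C@@H](O)[C@]1(C)C[C@]1(CC)C[C@@H](CC)[C@@H](CC=O)OOC(C)(C)OC | intermediate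
25 | (3R,4R)-4-ethyl-5-{(1S,2R)-1-ethyl-2-[(1R,2R,3E)-2-ethyl-1-hydroxyhex-3-en-1-yl]-2-methylcyclopropyl}-3-[(2-methoxypropan-2-yl)peroxy]pentanoic acid | CC/C=C/[C@@H](CC)[C@@H](O)[C@]1(C)C[C@]1(CC)C[C@@H](CC)[C@@H](CC(=O)O)OOC(C)(C)OC | intermediate
26 | methyl (3R,4R)-4-ethyl-5-{(1S,2R)-1-ethyl-2-[(1R,2R,3E)-2-ethyl-1-hydroxyhex-3-en-1-yl]-2-methylcyclopropyl}-3-[(2-methoxypropan-2-yl)peroxy]pentanoate | CC/C=C/[C@@H](CC)[C@@H](O)[C@]1(C)C[C@]1(CC)C[C@@H](CC)[C@@H](CC(=O)OC)OOC(C)(C)OC | intermediate
27 | methyl (3R,4R)-4-ethyl-5-{(1S,2R)-1-ethyl-2-[(1R,2R,3E)-2-ethyl-1-hydroxyhex-3-en-1-yl]-2-methylcyclopropyl}-3-hydroperoxypentanoate | CC/C=C/[C@@H](CC)[C@@H](O)[C@]1(C)C[C@]1(CC)C[C@@H](CC)[C@@H](CC(=O)OC)OO | intermediate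
28 | methyl 2-[(3R,4R,6R)-4,6-diethyl-6-[(2E,4R,5E)-4-ethyl-2-methylocta-2,5-dien-1-yl]-1,2-dioxan-3-yl]acetate | CC/C=C/[C@H](/C=C(\C)C[C@@]1(CC)C[C@@H](CC)[C@@H](CC(=O)OC)OO1)CC | target

## Step count and risks

Total steps: 14. Longest linear sequence: 10 (steps 4, 5, 6, 7, 8, 9, 11, 12, 13, 14).

Steps most likely to fail:

1. **Step 14 (proposed new method).** After ionisation the cation may undergo a hydride shift from C10, lose a proton at C6, or the hydroperoxide may be cleaved by the acid before it closes the ring; capture might also occur without full inversion. Fallback with known chemistry, setting out from 27: TMSBr in CH2Cl2 at −78 °C carries out the known stereoinvertive bromide opening of the cyclopropyl carbinol (the hydroperoxide is silylated in passing and freed on aqueous work-up) and should give methyl (3R,4R,6R,8E,10R,11E)-6-bromo-4,6,10-triethyl-3-hydroperoxy-8-methyltetradeca-8,11-dienoate F1. Cyclisation of this bromoalkyl hydroperoxide assisted by AgOCOCF3 (CH2Cl2, −40 °C, 2,6-di-tert-butylpyridine) then forms O1–C6 and comes back to the route at 28. This closure passes through the free C6 cation, so the C6 epimer would have to be removed by chromatography.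

2. **Step 8.** Ethyl transfer may show incomplete facial selectivity next to the quaternary ring carbon, the cyclic carbometallation pathway may compete, and the cyclopropylcarbinyl OAlEt2 group may ionise under the Lewis-acidic conditions. Fallback (auxiliary control in place of catalyst control), setting out from 17:
   - hydroboration of the terminal alkene with 9-BBN, then NaOH/H2O2, should give (1R,2R,3E)-2-ethyl-1-[(1R,2S)-2-ethyl-2-(3-hydroxypropyl)-1-methylcyclopropyl]hex-3-en-1-ol F2;
   - PhI(OAc)2/TEMPO gives 3-{(1S,2R)-1-ethyl-2-[(1R,2R,3E)-2-ethyl-1-hydroxyhex-3-en-1-yl]-2-methylcyclopropyl}propanal F3;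
   - condensation with SAMP gives the SAMP hydrazone of that aldehyde F4;
   - Enders alkylation (LDA, 2.2 equiv, THF; EtI, −100 °C to rt) should give the (2R)-2-ethyl SAMP hydrazone F5;
   - cleavage with aqueous oxalic acid returns to the route at 20, which is taken through the Wittig stage of step 9.

3. **Step 5.** Enantiofacial discrimination by the dioxaborolane may be poor on a tetrasubstituted allylic alcohol, and methylene transfer may be slow. Fallback (substrate control in place of reagent control), setting out from 12: MnO2 in CH2Cl2 gives (2Z)-3-ethyl-2-methylhexa-2,5-dienal F6. Allylboration with 8 under the conditions of step 7 should give (4Z,6R,7R,8E)-4,7-diethyl-5-methylundeca-1,4,8-trien-6-ol F7. Hydroxyl-directed Simmons–Smith cyclopropanation (Et2Zn, CH2I2, CH2Cl2, 0 °C), with the carbinol hydrogen eclipsing the alkene to relieve A(1,3) strain, should deliver CH2 to the face syn to the hydroxyl group. By the model used in step 5 this is the face that gives the (1R,2S) cyclopropane, so the sequence returns to the route at 17.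

Further compounds
F1 | step 14 | methyl (3R,4R,6R,8E,10R,11E)-6-bromo-4,6,10-triethyl-3-hydroperoxy-8-methyltetradeca-8,11-dienoate | CC/C=C/[C@H](/C=C(\C)C[C@@](Br)(CC)C[C@@H](CC)[C@@H](CC(=O)OC)OO)CC
F2 | step 8 | (1R,2R,3E)-2-ethyl-1-[(1R,2S)-2-ethyl-2-(3-hydroxypropyl)-1-methylcyclopropyl]hex-3-en-1-ol | CC/C=C/[C@@H](CC)[C@@H](O)[C@]1(C)C[C@]1(CC)CCCO
F3 | step 8 | 3-{(1S,2R)-1-ethyl-2-[(1R,2R,3E)-2-ethyl-1-hydroxyhex-3-en-1-yl]-2-methylcyclopropyl}propanal | CC/C=C/[C@@H](CC)[C@@H](O)[C@]1(C)C[C@]1(CC)CCC=O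
F4 | step 8 | SAMP hydrazone of F3 ((E)-N-[(2S)-2-(methoxymethyl)pyrrolidin-1-yl]imine) | CC/C=C/[C@@H](CC)[C@@H](O)[C@]1(C)C[C@]1(CC)CC/C=N/N2CCC[C@H]2COC
F5 | step 8 | SAMP hydrazone of 20 ((2R)-2-ethyl aldehyde hydrazone) | CC/C=C/[C@@H](CC)[C@@H](O)[C@]1(C)C[C@]1(CC)C[C@@H](CC)/C=N/N2CCC[C@H]2COC
F6 | step 5 | (2Z)-3-ethyl-2-methylhexa-2,5-dienal | O=C/C(C)=C(\CC=C)CC
F7 | step 5 | (4Z,6R,7R,8E)-4,7-diethyl-5-methylundeca-1,4,8-trien-6-ol | CC/C=C/[C@@H](CC)[C@@H](O)/C(C)=C(\CC=C)CC
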